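(The numbers were drawn at random within sensible limits; the rest is arithmetic.)

Two nucleophiles, one intermediate.

in all of them: substrate 0.0020 M; time 12 s
- Friday's: first nucleophile 0.950 equiv; second nucleophile 3.00 equiv (in portions, 5, over 2.5 s); temperature 25 °C; first portion at the start, last at 2.5 s
- Saturday's: first nucleophile 0.950 equiv (fed, over 2.5 s); second nucleophile 3.00 equiv; temperature 25 °C; all else is in the flask from the start; the feed brings no volume worth counting
- Tuesday's: first nucleophile 0.950 equiv (fed, over 2.5 s); second nucleophile 3.00 equiv; the addition at 5 °C, then warmed to 25 °C; the feed brings no volume worth counting
- Monday's: first nucleophile 0.950 equiv; second nucleophile 3.00 equiv; everything together at the start at 5 °C, warmed to 25 °C at 2.5 s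
- Wednesday's: first nucleophile 0.950 equiv; second nucleophile 3.00 equiv; temperature 25 °C; everything together at the start

    substrate → intermediate (k1 = 0.249 s⁻¹, Ea1 = 72.0 kJ mol⁻¹)
    first nucleophile + intermediate → target (k2 = 38200 M⁻¹ s⁻¹, Ea2 = 8.00 kJ mol⁻¹)
    second nucleophile + intermediate → other capture product (k3 = 5380 M⁻¹ s⁻¹, Ea3 = 12.0 kJ mol⁻¹)
    intermediate → solvolysis product (k4 = 99.7 s⁻¹, Ea4 = 68.0 kJ mol⁻¹)
    substrate + target → side product A (k5 = 7.97 M⁻¹ s⁻¹, Ea5 = 39.0 kJ mol⁻¹)
    intermediate → side product B (k6 = 0.122 s⁻¹, Ea6 = 75.0 kJ mol⁻¹)
    (constants at 25 °C)

- a species is counted by the substrate in it: one side product A counts as two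
- the constants hold at 25 °C; other temperatures follow from the activation energies

* which flask leads in share of target in target plus other capture product ("all alike" within 1.5 percentage points) (Friday's / Saturday's / Tuesday's / Monday's / Wednesday's / all alike)
* share of target in target plus other capture product at the end, Friday's
* share of target in target plus other capture product at the end, Saturday's
* share of target in target plus other capture product at the end, Tuesday's
* share of target in target plus other capture product at the end, Monday's
* share of target in target plus other capture product at the end, Wednesday's

**Zero point.** With equal rate constants, the charges would set the share of target at 24.1%. The selectivity factor, 7.10, moves it from there. Together they give the capture ratio ρ, the rate of target formation over the rate of other capture product, taken at the charged amounts: 2.25. The share at those amounts is ρ/(1+ρ), or 69.2%. Solvolysis is absent from ρ, which is a ratio of the two capture rates.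

**Milliseconds.** At the charged amounts and 25 °C, the intermediate lives 4.89 ms, far shorter than the 2.8 s half-life of substrate in Wednesday's flask. It therefore stays at a quasi-steady state, and each ionisation is shared out at the ratio of that instant.

**Seconds.** The dosing time of 2.5 s is close to that half-life, so the ratio during dosing counts. After Friday's first portion, ρ stands at 11.2, an instantaneous share of 91.8%, above the 69.2% of the charged amounts, so Friday's share should start high and end above Wednesday's. In Saturday's flask, the ratio starts from zero and climbs over the feed, so the share should end below 69.2%. In Wednesday's flask, the starting rates send 35.5% of ionised substrate to target, a third. Held over the whole charge of substrate, that starting split would take 37.3% of the first nucleophile's own charge and bring ρ down to 1.41, an instantaneous share of 58.5%. Wednesday's share should fall between 58.5% and 69.2%. The cooled flasks stay unreckoned here.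

**Longer times.** In Wednesday's flask, with substrate held as charged, target has a half-life of 43 s against side product A, longer than the 12 s of the run, so this loss should stay a small correction. By the end of Wednesday's flask, the half-life of substrate reckons 5.04% of it still present.

**Forecast.** The forecast named Friday's, with 71.5% for Friday's, 57.3% for Saturday's, 63.3% for Tuesday's, 65.5% for Monday's and 65% for Wednesday's, holding that “dosing in the second nucleophile favours target”.

**Result.** Friday's leads at 71.6%, with Saturday's at 57.4%, Tuesday's at 63.2%, Monday's at 65.3% and Wednesday's at 65.1%. Wednesday's share lies below 69.2% and above 58.5%. Read as a ratio, Friday's share is 2.52, which is 1.12 times ρ. The same flask as Friday's with 5.10 equiv of second nucleophile has ρ of 1.32. Multiplied by the same factor, that gives 1.48, a share of 59.7%, and that neighbouring flask ends at 60.4%.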